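**Retrosynthetic overview**
- Key disconnection: the benzylic C–O bond O1–C2 of the dihydrofuran (ring B). Its closure onto a benzylic cation forms the ring and fixes C2; the C3–C3a bond is made just before it in the same flask.
- This leads to two achiral pieces: a 2-allyl-4,5-dimethoxyphenoxenium (oxocarbenium) ion, released from a quinone monoketal by a chiral acid, and (Z)-isoelemicin.
- The quinone monoketal comes from 2-allyl-4,5-dimethoxyphenol by oxidative C–O bond formation (methoxylation para to OH).
- The phenol comes from 3,4-dimethoxyphenol by O-allylation and Claisen rearrangement; (Z)-isoelemicin comes from 3,4,5-trimethoxybenzaldehyde by Wittig olefination.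
- Ring order: ring A (carbocycle) is bought as an arene and dearomatised; ring B (dihydrofuran) is formed last, together with all three stereocentres.

Assumption: benzofuran numbering (O1, C2, C3, C3a, C4 to C7, C7a) is used; the target is (2R,3S,3aS), with aryl and methyl cis and allyl trans to both. IDPi-A is the C2-symmetric imidodiphosphorimidate Brønsted acid built from two 3,3'-bis[3,5-bis(trifluoromethyl)phenyl]-1,1'-bi-2-naphthol units with N-trifluoromethylsulfonyl groups on phosphorus; which catalyst enantiomer gives the (2R,3S,3aS) series must be found in one screening run, and "IDPi-A" stands for that one.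

**Step 1**
Reactants: 1 3,4-dimethoxyphenol; 2 allyl bromide
Product: 3 4-(allyloxy)-1,2-dimethoxybenzene
Conditions: K2CO3, acetone, reflux
Reagents that add atoms: none
Why: Williamson ether synthesis, SN2 attack of the phenoxide on the primary allylic bromide; no stereocentre is formed.

**Step 2**
Reactants: 3 4-(allyloxy)-1,2-dimethoxybenzene
Product: 5 2-allyl-4,5-dimethoxyphenol, via Claisen dienone 4 (not isolated)
Conditions: PhNEt2, 195 °C
Reagents that add atoms: none
Why: Aromatic Claisen rearrangement, the [3,3] shift goes to the unhindered ortho carbon (para to the 3-methoxy group) and dienone 4 tautomerises to the phenol.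

**Step 3**
Reactants: 5 2-allyl-4,5-dimethoxyphenol
Product: 6 2-allyl-4,4,5-trimethoxycyclohexa-2,5-dien-1-one
Conditions: PhI(OAc)2, MeOH, 0 °C
Reagents that add atoms: methanol, SMILES CO
Why: Oxidative dearomatisation of a para-methoxyphenol to a quinone monoketal, the phenol binds to iodine and methanol attacks the methoxy-bearing para carbon (C–O bond formation); the allyl group is inert.

**Step 4**
Reactants: 7 3,4,5-trimethoxybenzaldehyde; 8 ethyltriphenylphosphonium bromide
Product: 10 (Z)-1,2,3-trimethoxy-5-(prop-1-en-1-yl)benzene, via ethylidenetriphenylphosphorane 9 (not isolated)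
Conditions: NaN(SiMe3)2, THF, −78 °C to rt; AgNO3–SiO2 chromatography
Reagents that add atoms: none
Why: Wittig olefination with a non-stabilised ylide under lithium-free conditions gives the cis-oxaphosphetane kinetically and hence the (Z)-alkene (expected about 9:1), the minor (E)-isomer being removed on silver-nitrate silica.

**Step 5**
Reactants: 6 2-allyl-4,4,5-trimethoxycyclohexa-2,5-dien-1-one; 10 (Z)-1,2,3-trimethoxy-5-(prop-1-en-1-yl)benzene (1.5 equiv)
Product: 14 (2R,3S,3aS)-3a-allyl-5-methoxy-3-methyl-2-(3,4,5-trimethoxyphenyl)-3,3a-dihydro-1-benzofuran-6(2H)-one, via oxocarbenium ion 11 (not isolated), via benzylic cation 12 (not isolated), via O-methyl oxocarbenium ion 13 (not isolated)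
Conditions: IDPi-A (5 mol %), CHCl3, −60 °C; then H2O (3 equiv), −20 °C
Reagents that add atoms: water, SMILES O
Why: Proposed new method: the confined chiral acid ionises ketal 6 to cation 11, which stays paired with the chiral anion; the (Z)-alkene adds through its methyl-bearing carbon to the allyl-bearing ring carbon on the face the anion leaves open, with aryl and methyl both stacked over the cationic ring (endo), which sets C3a and C3; benzylic cation 12 is then closed by the ring carbonyl oxygen, and this key C–O bond forms ring B, fixes C2 with aryl anti to allyl and cis to methyl, and diverts 12 from the competing carbon closure to a bicyclo[3.2.1]octane; water hydrolyses 13 to 14 (the C6 carbonyl oxygen comes from water) and returns the proton; the closest known chemistry is the racemic acid-promoted (3+2) annulation of quinone monoketals with propenylbenzenes and counteranion-directed asymmetric additions of alkenes to oxocarbenium ions, but no enantioselective version of this annulation is known.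

**Compound list**
1 | 3,4-dimethoxyphenol | COc1ccc(O)cc1OC | starting material
2 | allyl bromide | C=CCBr | starting material
3 | 4-(allyloxy)-1,2-dimethoxybenzene | C=CCOc1ccc(OC)c(OC)c1 | intermediate
4 | 6-allyl-3,4-dimethoxycyclohexa-2,4-dien-1-one (racemic, not isolated) | C=CCC1C=C(OC)C(OC)=CC1=O | intermediate
5 | 2-allyl-4,5-dimethoxyphenol | C=CCc1cc(OC)c(OC)cc1O | intermediate
6 | 2-allyl-4,4,5-trimethoxycyclohexa-2,5-dien-1-one | C=CCC1=CC(OC)(OC)C(OC)=CC1=O | intermediate
7 | 3,4,5-trimethoxybenzaldehyde | COc1cc(C=O)cc(OC)c1OC | starting material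
8 | ethyltriphenylphosphonium bromide | CC[P+](c1ccccc1)(c1ccccc1)c1ccccc1.[Br-] | starting material
9 | ethylidenetriphenylphosphorane (not isolated) | CC=P(c1ccccc1)(c1ccccc1)c1ccccc1 | intermediate
10 | (Z)-1,2,3-trimethoxy-5-(prop-1-en-1-yl)benzene, (Z)-isoelemicin | C/C=C\c1cc(OC)c(OC)c(OC)c1 | intermediate
11 | 2-allyl-4,5-dimethoxyphenoxenium ion, drawn as its 4-O-methyl oxocarbenium form (achiral, not isolated) | C=CCC1=CC(=[O+]C)C(OC)=CC1=O | intermediate
12 | 6-allyl-3,4-dimethoxy-6-[1-(3,4,5-trimethoxyphenyl)propan-1-ylium-2-yl]cyclohexa-2,4-dien-1-one, configured as 14 at C3 and C3a (not isolated) | C=CC[C@]1([C@H](C)[CH+]c2cc(OC)c(OC)c(OC)c2)C=C(OC)C(OC)=CC1=O | intermediate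
13 | oxocarbenium ion of 14 carrying a methyl group on the C6 oxygen (not isolated) | C=CC[C@]12C=C(OC)C(=[O+]C)C=C1O[C@@H](c1cc(OC)c(OC)c(OC)c1)[C@H]2C | intermediate
14 | (2R,3S,3aS)-3a-allyl-5-methoxy-3-methyl-2-(3,4,5-trimethoxyphenyl)-3,3a-dihydro-1-benzofuran-6(2H)-one | C=CC[C@]12C=C(OC)C(=O)C=C1O[C@@H](c1cc(OC)c(OC)c(OC)c1)[C@H]2C | target

**Step count and risks**
Total steps: 5. Longest linear sequence: 4 (steps 1, 2, 3, 5).

Most likely to fail, in this order:

Step 5 (the proposed annulation). Enantio- and diastereocontrol by the chiral anion is untested; the alkene may isomerise or oligomerise under acid; and cation 12 may close on carbon to give the bicyclo[3.2.1]octane isomer. Fallback with known chemistry: setting out from 6 and 10, the annulation is run with an achiral strong acid (CF3SO3H, 10 mol %, MeCN, −30 °C), as is known in racemic form for the methylenedioxyphenyl analogues. This gives 14 together with its mirror image, the (2S,3R,3aR)-enantiomer F1. The two are separated by preparative HPLC on an amylose tris(3,5-dimethylphenylcarbamate) phase, and the route is rejoined at 14.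

Step 4 (Z-selectivity of the Wittig reaction). An electron-rich aldehyde can give a poorer Z/E ratio, and the (E)-isomer would lead to the C3-epimeric series in step 5. Fallback: setting out from 7, CBr4/PPh3 gives 5-(2,2-dibromovinyl)-1,2,3-trimethoxybenzene F2 (Corey–Fuchs). Treatment with n-BuLi (2 equiv) and then MeI gives 1,2,3-trimethoxy-5-(prop-1-yn-1-yl)benzene F3. Semihydrogenation over Pd/CaCO3 poisoned with Pb(OAc)2 and quinoline (H2, 1 atm) gives the (Z)-alkene, and the route is rejoined at 10.

Step 3 (oxidative ketalisation). Competing attack at the allyl-bearing ortho carbon or over-oxidation to the quinone would lower the yield of the acid-labile ketal. Fallback: setting out from 5, MeI/K2CO3 gives 1-allyl-2,4,5-trimethoxybenzene F4. Anodic oxidation (Pt anode, KOH, MeOH, 0 °C) gives the quinone bisketal 1-allyl-3,3,4,6,6-pentamethoxycyclohexa-1,4-diene F5. Brief treatment with aqueous AcOH in acetone at 0 °C hydrolyses only the ketal next to the allyl-bearing carbon, because its oxocarbenium ion is stabilised through the vinylogous methoxy group, and the route is rejoined at 6.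

**Further compounds**
F1 | step 5 | (2S,3R,3aR)-3a-allyl-5-methoxy-3-methyl-2-(3,4,5-trimethoxyphenyl)-3,3a-dihydro-1-benzofuran-6(2H)-one | C=CC[C@@]12C=C(OC)C(=O)C=C1O[C@H](c1cc(OC)c(OC)c(OC)c1)[C@@H]2C
F2 | step 4 | 5-(2,2-dibromovinyl)-1,2,3-trimethoxybenzene | COc1cc(C=C(Br)Br)cc(OC)c1OC
F3 | step 4 | 1,2,3-trimethoxy-5-(prop-1-yn-1-yl)benzene | CC#Cc1cc(OC)c(OC)c(OC)c1
F4 | step 3 | 1-allyl-2,4,5-trimethoxybenzene | C=CCc1cc(OC)c(OC)cc1OC
F5 | step 3 | 1-allyl-3,3,4,6,6-pentamethoxycyclohexa-1,4-diene | C=CCC1=CC(OC)(OC)C(OC)=CC1(OC)OC
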